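In a one-step world with [nucleophile] held steady (pseudo-first-order), the count of turnovers, ln(charged electrophile / electrophile left), grows in step with time and with [nucleophile]. I test that picture on the two earlier runs, alder and cedar.

| flask | electrophile | nucleophile | remark | time |
|---|---|---|---|---|
| alder | 0.20 M | 0.53 equiv | run made earlier |  |
| cedar | 0.20 M | 1.4 equiv | run made earlier |  |
| violet | 0.20 M | 0.800 equiv |  | 10 h |
| ochre | 0.20 M | 1.20 equiv |  | 10 h |
| amber | 0.20 M | 1.80 equiv |  | 10 h |

| run | time / h | electrophile / % | product / % |
|---|---|---|---|
| alder | 0.417 | 95 | 1 |
| alder | 1.00 | 91 | 10 |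
| alder | 2.00 | 85 | 10 |
| alder | 3.00 | 80 | 14 |
| alder | 4.00 | 74 | 16 |
| alder | 6.00 | 67 | 20 |
| alder | 8.00 | 63 | 20 |
| cedar | 1.00 | 83 | 17 |
| cedar | 2.00 | 68 | 22 |
| cedar | 3.00 | 63 | 30 |
| cedar | 4.00 | 55 | 36 |
| cedar | 5.00 | 48 | 40 |
| cedar | 6.00 | 43 | 47 |
| cedar | 8.00 | 38 | 50 |

(scatter of a reading: 1.5 percentage points)

- what has gone from electrophile into another species counts as reacted, even if it can come back

* part of the electrophile that has reacted at the end, violet
* part of the electrophile that has reacted at the end, ochre
* part of the electrophile that has reacted at the end, amber
* what raising the equivalents of nucleophile from its lowest to its highest value here does to the part of the electrophile that has reacted (changes below 5 percentage points count as none) (it falls / it rises / no change)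

At 8.00 h alder has counted 0.462 turnovers and cedar 0.968. Scaling both to 10 h by time gives 0.578 and 1.21. A straight line between them in equivalents then puts violet at 53.9% reacted.

Time is the weak link. Cedar counts 0.598 in its first 4.00 h but less, 0.370, in the next stretch of that length. So I carry each run on at the pace of its last stretch. Alder reaches 0.543 and cedar 1.15. The slope between them, the turnovers won per equivalent of nucleophile by the asked time, is 0.701. This costs two readings from each run and one line, and amber lies beyond the line's end.

| flask | nucleophile | turnovers | reacted |
|---|---|---|---|
| violet | 0.800 equiv | 0.732 | 51.9% |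
| ochre | 1.20 equiv | 1.01 | 63.7% |
| amber | 1.80 equiv | 1.43 | 76.1% |

The forecast says 51% for violet, 62% for ochre and 74% for amber, and its verdict on the part reacted is "it rises". Its way there reads “Interpolating this roughly linearly in equivalents”. My amber stands higher than its figure.

The flasks give 50.3% for violet, 61.7% for ochre and 75.5% for amber. The verdict on the part reacted is "it rises", by 25 percentage points from the lowest to the highest equivalents.

    electrophile + nucleophile → acid set free + product (k = 0.656 M⁻¹ h⁻¹)
    electrophile ⇌ dormant form (K = 0.800, k = 0.0318 h⁻¹)
    nucleophile + acid set free ⇌ protonated nucleophile, settled at all times (K = 3300 M⁻¹)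

The rise comes from the equivalents: given violet's equivalents, amber falls from 75.5% to 50.3%. In turnovers, my slope predicts a step of 0.701 from violet to amber. The flasks' own counts are 0.699 and 1.41, a step of 0.707.

A further flask is like violet but holds 2.00 equiv of nucleophile. The slope gives it 1.57 turnovers, so 79.2% reacted. It computes to 79.2%.

(The runs were computed for an exercise, noise included.)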